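**Strategy.** Everything rests on opening the trans-decalin at C4–C5 and C9–C10. One Cp2TiCl radical cascade on an acyclic epoxydiene closes ring A, then ring B, and sets C4, C5, C9 and C10 from the C6 carbinol. The target invites this: C3 of ring A is a plain methylene, while the neighbouring quaternary C4 holds the oxygenated carbon C18 equatorially, so a C4–C18 oxirane supplies the C4 radical and the C18 hydroxyl at once; in ring B the equatorial C6 oxygen steers the fold and the C8 exocyclic methylene is where the cascade ends. The precursor is a (6S)-silyloxy (E,E)-diene ending in a 2-methyloxirane, used as both epimers. Alkyne homologation and a vinylogous aldol attach the butenolide chain.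

Key step: step 14

Remark on locants: C1–C20 in the text are labdane locants (C17 exocyclic methylene carbon, C18 the oxygenated carbon on C4, C19 and C20 the methyls on C4 and C10, C16 the methyl on C13). Butenolide atoms are primed (C2'–C5'). Systematic names of open-chain compounds carry their own numbering.

Assumption: (R)-BINOL is taken to direct attack to the Re face of the enal carbonyl in the vinylogous aldol; should the sense prove opposite, (S)-BINOL is used and nothing else changes.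

Step 1
Reactants: 1 but-3-yn-1-ol
Product: 2 tert-butyl(but-3-yn-1-yloxy)dimethylsilane
Conditions: TBSCl, imidazole, CH2Cl2, 0 °C to rt
Reagents that add atoms: tert-butyldimethylsilyl chloride, CC(C)(C)[Si](C)(C)Cl
Why: Imidazole-promoted silylation of a primary alcohol masks the future C6 oxygen for the organoaluminium chemistry.

Step 2
Reactants: 2 tert-butyl(but-3-yn-1-yloxy)dimethylsilane; 3 ethylene oxide
Product: 6 (E)-6-(tert-butyldimethylsilyloxy)-4-methylhex-3-en-1-ol, via alkenylalane 4 (not isolated), via lithium alanate 5 (not isolated)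
Conditions: AlMe3, Cp2ZrCl2 (0.25 equiv), CH2Cl2, 0 °C to rt; then n-BuLi, hexane/THF, −78 to 0 °C; then 3, 0 °C to rt
Reagents that add atoms: trimethylaluminium, C[Al](C)C
Why: Negishi zirconium-catalysed methylalumination adds methyl and aluminium syn with the methyl on the internal carbon, and the derived alanate opens the oxirane with retention, which fixes the E C8=C9 alkene.

Step 3
Reactants: 6 (E)-6-(tert-butyldimethylsilyloxy)-4-methylhex-3-en-1-ol
Product: 7 (E)-tert-butyl{[6-(4-methoxybenzyloxy)-3-methylhex-3-en-1-yl]oxy}dimethylsilane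
Conditions: NaH, PMBCl, n-Bu4NI (cat.), THF/DMF, 0 °C to rt
Reagents that add atoms: 4-methoxybenzyl chloride, COc1ccc(CCl)cc1
Why: Williamson etherification of the primary alkoxide protects the future C12 oxygen with a group that is inert to radicals and orthogonal to silyl ethers.

Step 4
Reactants: 7 (E)-tert-butyl{[6-(4-methoxybenzyloxy)-3-methylhex-3-en-1-yl]oxy}dimethylsilane
Product: 8 (E)-6-(4-methoxybenzyloxy)-3-methylhex-3-en-1-ol
Conditions: n-Bu4NF, THF, rt
Reagents that add atoms: none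
Why: Fluoride cleavage of the primary silyl ether leaves the PMB ether and the alkene untouched.

Step 5
Reactants: 8 (E)-6-(4-methoxybenzyloxy)-3-methylhex-3-en-1-ol
Product: 9 (E)-6-(4-methoxybenzyloxy)-3-methylhex-3-enal
Conditions: Dess–Martin periodinane, NaHCO3, CH2Cl2, 0 °C; used at once
Reagents that add atoms: none
Why: Buffered Dess–Martin oxidation should give the β,γ-unsaturated aldehyde without moving the alkene into conjugation.

Step 6
Reactants: 9 (E)-6-(4-methoxybenzyloxy)-3-methylhex-3-enal; 10 hept-1-en-6-yne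
Product: 12 rac-(3E)-1-(4-methoxybenzyloxy)-4-methyltrideca-3,12-dien-7-yn-6-ol, via lithium acetylide 11 (not isolated)
Conditions: 10, n-BuLi, THF, −78 °C; then 9, −78 °C
Reagents that add atoms: none
Why: 1,2-Addition of a lithium acetylide to the aldehyde at low temperature outruns enolisation and forms the C5–C6 bond, the carbinol being racemic at this stage.

Step 7
Reactants: 12 rac-(3E)-1-(4-methoxybenzyloxy)-4-methyltrideca-3,12-dien-7-yn-6-ol
Product: 13 (3E)-1-(4-methoxybenzyloxy)-4-methyltrideca-3,12-dien-7-yn-6-one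
Conditions: Dess–Martin periodinane, NaHCO3, CH2Cl2, 0 °C
Reagents that add atoms: none
Why: Dess–Martin oxidation of a propargylic alcohol gives the ynone under non-basic conditions that spare the skipped alkene.

Step 8
Reactants: 13 (3E)-1-(4-methoxybenzyloxy)-4-methyltrideca-3,12-dien-7-yn-6-one
Product: 14 (3E,6S)-1-(4-methoxybenzyloxy)-4-methyltrideca-3,12-dien-7-yn-6-ol
Conditions: Ru[(S,S)-TsDPEN](p-cymene) (1 mol %), i-PrOH, rt
Reagents that add atoms: none
Why: Noyori asymmetric transfer hydrogenation of an alkynyl ketone with the (S,S)-catalyst should deliver hydride to the face that gives the S propargylic alcohol, which sets C6 under base-free conditions.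

Step 9
Reactants: 14 (3E,6S)-1-(4-methoxybenzyloxy)-4-methyltrideca-3,12-dien-7-yn-6-ol
Product: 16 (3E,6S,7Z)-8-iodo-1-(4-methoxybenzyloxy)-4-methyltrideca-3,7,12-trien-6-ol, via cyclic alanate 15 (not isolated)
Conditions: NaAlH2(OCH2CH2OMe)2, THF, 0 °C to rt; then EtOAc; then I2, THF, −78 to 0 °C
Reagents that add atoms: iodine, [I][I]
Why: Hydroxyl-directed trans-hydroalumination of the propargylic alcohol puts aluminium on the distal carbon (C10) in a five-membered alanate, and iodinolysis with retention gives the Z iodide while isolated alkenes stay inert.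

Step 10
Reactants: 16 (3E,6S,7Z)-8-iodo-1-(4-methoxybenzyloxy)-4-methyltrideca-3,7,12-trien-6-ol
Product: 17 (3E,6S,7E)-1-(4-methoxybenzyloxy)-4,8-dimethyltrideca-3,7,12-trien-6-ol
Conditions: Me2CuLi (from CuI and MeLi, excess), Et2O, 0 °C
Reagents that add atoms: lithium dimethylcuprate, [Li+].C[Cu-]C
Why: Gilman cuprate coupling replaces the vinylic iodine by methyl (C20) with retention, giving the E C5=C10 alkene with the methyl cis to C6.

Step 11
Reactants: 17 (3E,6S,7E)-1-(4-methoxybenzyloxy)-4,8-dimethyltrideca-3,7,12-trien-6-ol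
Product: 18 (3E,6S,7E)-6-(tert-butyldimethylsilyloxy)-1-(4-methoxybenzyloxy)-4,8-dimethyltrideca-3,7,12-triene
Conditions: TBSCl, imidazole, DMF, rt
Reagents that add atoms: tert-butyldimethylsilyl chloride, CC(C)(C)[Si](C)(C)Cl
Why: Silylation of the secondary allylic alcohol gives a robust ether that survives the oxidation, ylide and radical steps.

Step 12
Reactants: 18 (3E,6S,7E)-6-(tert-butyldimethylsilyloxy)-1-(4-methoxybenzyloxy)-4,8-dimethyltrideca-3,7,12-triene
Product: 19 (6E,8S,10E)-8-(tert-butyldimethylsilyloxy)-13-(4-methoxybenzyloxy)-6,10-dimethyltrideca-6,10-dien-2-one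
Conditions: PdCl2 (10 mol %), CuCl, O2 (1 atm), DMF/H2O 7:1, rt
Reagents that add atoms: water, O
Why: Tsuji–Wacker oxidation is selective for the monosubstituted alkene (Markovnikov hydroxypalladation), the trisubstituted alkenes and both ethers being inert.

Step 13
Reactants: 19 (6E,8S,10E)-8-(tert-butyldimethylsilyloxy)-13-(4-methoxybenzyloxy)-6,10-dimethyltrideca-6,10-dien-2-one
Product: 20 2-methyl-2-[(4E,6S,8E)-6-(tert-butyldimethylsilyloxy)-11-(4-methoxybenzyloxy)-4,8-dimethylundeca-4,8-dien-1-yl]oxirane (both C4 epimers)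
Conditions: Me3S+ I−, n-BuLi, THF, −10 °C; then 19, −10 °C to rt
Reagents that add atoms: trimethylsulfonium iodide, C[S+](C)C.[I-]
Why: Corey–Chaykovsky methylenation adds C18 and closes the oxirane, and the new centre C4 may form as both epimers because the next step makes it planar.

Step 14
Reactants: 20 2-methyl-2-[(4E,6S,8E)-6-(tert-butyldimethylsilyloxy)-11-(4-methoxybenzyloxy)-4,8-dimethylundeca-4,8-dien-1-yl]oxirane (both C4 epimers)
Product: 25 6α-(tert-butyldimethylsilyloxy)-12-(4-methoxybenzyloxy)-13,14,15,16-tetranorlabd-8(17)-en-18-ol, via C4 radical 21 (not isolated), via monocyclic C10 radical 22 (not isolated), via bicyclic C8 radical 23 (not isolated), via titanium alkoxide 24 (not isolated)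
Conditions: Cp2TiCl (2.2 equiv, from Cp2TiCl2 and Mn dust in THF) added slowly to 20, THF (0.01 M), rt; aq. NaH2PO4
Reagents that add atoms: none
Why: Proposed new method: Cp2TiCl (trivalent titanium) gives one electron to the oxirane of either epimer of 20 and the C4–O bond breaks, so both epimers give the same planar tertiary radical 21 with a CH2OTi(Cl)Cp2 arm; 21 adds to C5 of the E C5=C10 alkene (6-endo-trig, chair, ring A) to give the tertiary C10 radical 22, 22 adds to C9 of the E C8=C9 alkene (6-endo-trig, chair, ring B) to give the tertiary C8 radical 23, and a second Cp2TiCl takes a hydrogen from the C8 methyl (radical capture, then β-hydride elimination) to leave the exocyclic alkene in alkoxide 24, hydrolysed on work-up. The closest known reaction type is the Cp2TiCl radical cyclization of trisubstituted epoxypolyprenes ending in an exocyclic alkene, together with the known Cp2TiCl opening of 2,2-disubstituted oxiranes to tertiary β-titanoxy radicals; new is that the oxygen stays on the exocyclic carbon C18 and that an allylic silyl ether flanks the first alkene. C5 and C10 (trans fusion) and C9 (equatorial chain) follow from the E geometry of both alkenes in the chair–chair fold, C4 from the bulky CH2OTi(Cl)Cp2 group choosing the equatorial site away from the methyl on C10, and the sense of the whole fold from C6. The selectivity needed is one face of C5 relative to C6: H6 lies in the C5=C10 plane to escape allylic 1,3-strain with the cis methyl on C10, the branched C7 methylene then shields one face and the radical enters on the other, past the silyloxy group in the outside position, which is the fold that ends with O6 equatorial in ring B and not 1,3-diaxial to the angular methyl. Ethers, silyl ethers and isolated trisubstituted alkenes do not react with Cp2TiCl, and slow addition of the titanium reagent to dilute 20 keeps a second Cp2TiCl from capturing 21 before it cyclizes.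

Step 15
Reactants: 25 6α-(tert-butyldimethylsilyloxy)-12-(4-methoxybenzyloxy)-13,14,15,16-tetranorlabd-8(17)-en-18-ol
Product: 26 6α-(tert-butyldimethylsilyloxy)-12-(4-methoxybenzyloxy)-18-(triethylsilyloxy)-13,14,15,16-tetranorlabd-8(17)-ene
Conditions: TESCl, imidazole, DMAP (cat.), DMF, rt
Reagents that add atoms: triethylsilyl chloride, CC[Si](Cl)(CC)CC
Why: Silylation of the neopentyl primary alcohol as the TES ether gives a group that can later be removed in the presence of secondary TBS ethers.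

Step 16
Reactants: 26 6α-(tert-butyldimethylsilyloxy)-12-(4-methoxybenzyloxy)-18-(triethylsilyloxy)-13,14,15,16-tetranorlabd-8(17)-ene
Product: 27 6α-(tert-butyldimethylsilyloxy)-18-(triethylsilyloxy)-13,14,15,16-tetranorlabd-8(17)-en-12-ol
Conditions: DDQ, CH2Cl2/pH 7 buffer 10:1, 0 °C
Reagents that add atoms: none
Why: Oxidative PMB cleavage by DDQ (benzylic hydride abstraction, then hydrolysis) in buffered medium leaves the silyl ethers and the 1,1-disubstituted alkene intact.

Step 17
Reactants: 27 6α-(tert-butyldimethylsilyloxy)-18-(triethylsilyloxy)-13,14,15,16-tetranorlabd-8(17)-en-12-ol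
Product: 28 12-iodo-6α-(tert-butyldimethylsilyloxy)-18-(triethylsilyloxy)-13,14,15,16-tetranorlabd-8(17)-ene
Conditions: I2, PPh3, imidazole, CH2Cl2, 0 °C to rt
Reagents that add atoms: iodine, [I][I]
Why: Appel-type iodination converts the unhindered primary alcohol into the iodide by SN2 displacement of the alkoxyphosphonium ion.

Step 18
Reactants: 28 12-iodo-6α-(tert-butyldimethylsilyloxy)-18-(triethylsilyloxy)-13,14,15,16-tetranorlabd-8(17)-ene; 29 lithium acetylide–ethylenediamine complex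
Product: 30 6α-(tert-butyldimethylsilyloxy)-18-(triethylsilyloxy)-15,16-dinorlabd-8(17)-en-13-yne
Conditions: 29, DMSO/THF, 0 °C to rt
Reagents that add atoms: none
Why: SN2 alkylation of lithium acetylide by the primary iodide in DMSO adds C13 and C14 as a terminal alkyne.

Step 19
Reactants: 30 6α-(tert-butyldimethylsilyloxy)-18-(triethylsilyloxy)-15,16-dinorlabd-8(17)-en-13-yne
Product: 33 (13E)-6α-(tert-butyldimethylsilyloxy)-18-(triethylsilyloxy)labda-8(17),13-dien-15-ol, via alkenylalane 31 (not isolated), via lithium alanate 32 (not isolated)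
Conditions: AlMe3, Cp2ZrCl2, CH2Cl2, 0 °C to rt; then n-BuLi, THF, −78 °C; then (CH2O)n, −78 °C to rt
Reagents that add atoms: trimethylaluminium, C[Al](C)C; formaldehyde (as paraformaldehyde), C=O
Why: Negishi methylalumination (syn, methyl C16 on C13) followed by hydroxymethylation of the alanate gives the E allylic alcohol directly, and the 1,1-disubstituted alkene does not react.

Step 20
Reactants: 33 (13E)-6α-(tert-butyldimethylsilyloxy)-18-(triethylsilyloxy)labda-8(17),13-dien-15-ol
Product: 34 (13E)-6α-(tert-butyldimethylsilyloxy)-18-(triethylsilyloxy)labda-8(17),13-dien-15-al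
Conditions: MnO2, CH2Cl2, rt
Reagents that add atoms: none
Why: MnO2 oxidises only the allylic alcohol and does not isomerise the E alkene.

Step 21
Reactants: 35 4-methylfuran-2(5H)-one
Product: 36 4-methyl-2-(trimethylsilyloxy)furan
Conditions: TMSOTf, Et3N, Et2O, 0 °C; distillation
Reagents that add atoms: trimethylsilyl triflate, C[Si](C)(C)OS(=O)(=O)C(F)(F)F
Why: Soft enolisation and O-silylation of the butenolide give the aromatic silyl dienol ether, with TMS chosen so that silyl transfer can turn over the aldol catalyst.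

Step 22
Reactants: 34 (13E)-6α-(tert-butyldimethylsilyloxy)-18-(triethylsilyloxy)labda-8(17),13-dien-15-al; 36 4-methyl-2-(trimethylsilyloxy)furan
Product: 37 (13E,15S)-6α-(tert-butyldimethylsilyloxy)-15-hydroxy-15-[(2S)-3-methyl-5-oxo-2,5-dihydrofuran-2-yl]-18-(triethylsilyloxy)labda-8(17),13-diene
Conditions: Ti(OiPr)4/(R)-BINOL (1:1, 20 mol %), Et2O, −20 °C; then aq. citric acid, THF, 0 °C
Reagents that add atoms: none
Why: In this titanium–BINOLate-catalysed vinylogous Mukaiyama aldol the furan should attack through C5' the Re face of the bound enal in an open transition state, the catalyst setting C15 (S) and the threo preference of Lewis-acid-promoted silyloxyfuran additions setting C5' (S).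

Step 23
Reactants: 37 (13E,15S)-6α-(tert-butyldimethylsilyloxy)-15-hydroxy-15-[(2S)-3-methyl-5-oxo-2,5-dihydrofuran-2-yl]-18-(triethylsilyloxy)labda-8(17),13-diene
Product: 38 (13E,15S)-6α,15-bis(tert-butyldimethylsilyloxy)-15-[(2S)-3-methyl-5-oxo-2,5-dihydrofuran-2-yl]-18-(triethylsilyloxy)labda-8(17),13-diene
Conditions: TBSOTf, 2,6-lutidine, CH2Cl2, −78 °C
Reagents that add atoms: tert-butyldimethylsilyl triflate, CC(C)(C)[Si](C)(C)OS(=O)(=O)C(F)(F)F
Why: Silyl triflate with a hindered weak base silylates the secondary allylic alcohol at low temperature without epimerising C5'.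

Step 24
Reactants: 38 (13E,15S)-6α,15-bis(tert-butyldimethylsilyloxy)-15-[(2S)-3-methyl-5-oxo-2,5-dihydrofuran-2-yl]-18-(triethylsilyloxy)labda-8(17),13-diene
Product: 39 (13E,15S)-6α,15-bis(tert-butyldimethylsilyloxy)-15-[(2S)-3-methyl-5-oxo-2,5-dihydrofuran-2-yl]labda-8(17),13-dien-18-ol
Conditions: PPTS (cat.), MeOH/CH2Cl2, 0 °C
Reagents that add atoms: none
Why: Acid-catalysed methanolysis should cleave the primary TES ether far faster than the two secondary TBS ethers.

Step 25
Reactants: 39 (13E,15S)-6α,15-bis(tert-butyldimethylsilyloxy)-15-[(2S)-3-methyl-5-oxo-2,5-dihydrofuran-2-yl]labda-8(17),13-dien-18-ol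
Product: 40 (13E,15S)-6α,15-bis(tert-butyldimethylsilyloxy)-15-[(2S)-3-methyl-5-oxo-2,5-dihydrofuran-2-yl]labda-8(17),13-dien-18-al
Conditions: Dess–Martin periodinane, NaHCO3, CH2Cl2, rt
Reagents that add atoms: none
Why: Dess–Martin oxidation converts the neopentyl alcohol into the non-enolisable C18 aldehyde without touching the butenolide or the alkenes.

Step 26
Reactants: 40 (13E,15S)-6α,15-bis(tert-butyldimethylsilyloxy)-15-[(2S)-3-methyl-5-oxo-2,5-dihydrofuran-2-yl]labda-8(17),13-dien-18-al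
Product: 41 CNP0113661.1, (13E,15S)-6α,15-dihydroxy-15-[(2S)-3-methyl-5-oxo-2,5-dihydrofuran-2-yl]labda-8(17),13-dien-18-al
Conditions: HF·pyridine, pyridine, THF, 0 °C to rt
Reagents that add atoms: none
Why: Acidic fluoride removes both TBS ethers while avoiding the basic conditions that would epimerise C5' of the butenolide.

**Compound list**

1 | but-3-yn-1-ol | C#CCCO | starting material
2 | tert-butyl(but-3-yn-1-yloxy)dimethylsilane | C#CCCO[Si](C)(C)C(C)(C)C | intermediate
3 | ethylene oxide | C1CO1 | starting material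
4 | (E)-[4-(tert-butyldimethylsilyloxy)-2-methylbut-1-en-1-yl]dimethylalane (formed in situ) | C[Al](C)/C=C(\C)CCO[Si](C)(C)C(C)(C)C | intermediate
5 | lithium butyl[(E)-4-(tert-butyldimethylsilyloxy)-2-methylbut-1-en-1-yl]dimethylalanate (formed in situ) | [Li+].CCCC[Al-](C)(C)/C=C(\C)CCO[Si](C)(C)C(C)(C)C | intermediate
6 | (E)-6-(tert-butyldimethylsilyloxy)-4-methylhex-3-en-1-ol | OCC/C=C(\C)CCO[Si](C)(C)C(C)(C)C | intermediate
7 | (E)-tert-butyl{[6-(4-methoxybenzyloxy)-3-methylhex-3-en-1-yl]oxy}dimethylsilane | COc1ccc(COCC/C=C(\C)CCO[Si](C)(C)C(C)(C)C)cc1 | intermediate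
8 | (E)-6-(4-methoxybenzyloxy)-3-methylhex-3-en-1-ol | COc1ccc(COCC/C=C(\C)CCO)cc1 | intermediate
9 | (E)-6-(4-methoxybenzyloxy)-3-methylhex-3-enal | COc1ccc(COCC/C=C(\C)CC=O)cc1 | intermediate
10 | hept-1-en-6-yne | C=CCCCC#C | starting material
11 | hept-6-en-1-yn-1-yllithium (formed in situ) | [Li]C#CCCCC=C | intermediate
12 | rac-(3E)-1-(4-methoxybenzyloxy)-4-methyltrideca-3,12-dien-7-yn-6-ol | COc1ccc(COCC/C=C(\C)CC(O)C#CCCCC=C)cc1 | intermediate
13 | (3E)-1-(4-methoxybenzyloxy)-4-methyltrideca-3,12-dien-7-yn-6-one | COc1ccc(COCC/C=C(\C)CC(=O)C#CCCCC=C)cc1 | intermediate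
14 | (3E,6S)-1-(4-methoxybenzyloxy)-4-methyltrideca-3,12-dien-7-yn-6-ol | COc1ccc(COCC/C=C(\C)C[C@H](O)C#CCCCC=C)cc1 | intermediate
15 | sodium bis(2-methoxyethoxy)alanate of 14, five-membered ring O6–Al–C10=C5–C6 (formed in situ) | [Na+].COc1ccc(COCC/C=C(\C)C[C@@H]2O[Al-](OCCOC)(OCCOC)C(CCCC=C)=C2)cc1 | intermediate
16 | (3E,6S,7Z)-8-iodo-1-(4-methoxybenzyloxy)-4-methyltrideca-3,7,12-trien-6-ol | COc1ccc(COCC/C=C(\C)C[C@H](O)/C=C(\I)CCCC=C)cc1 | intermediate
17 | (3E,6S,7E)-1-(4-methoxybenzyloxy)-4,8-dimethyltrideca-3,7,12-trien-6-ol | COc1ccc(COCC/C=C(\C)C[C@H](O)/C=C(\C)CCCC=C)cc1 | intermediate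
18 | (3E,6S,7E)-6-(tert-butyldimethylsilyloxy)-1-(4-methoxybenzyloxy)-4,8-dimethyltrideca-3,7,12-triene | COc1ccc(COCC/C=C(\C)C[C@H](O[Si](C)(C)C(C)(C)C)/C=C(\C)CCCC=C)cc1 | intermediate
19 | (6E,8S,10E)-8-(tert-butyldimethylsilyloxy)-13-(4-methoxybenzyloxy)-6,10-dimethyltrideca-6,10-dien-2-one | COc1ccc(COCC/C=C(\C)C[C@H](O[Si](C)(C)C(C)(C)C)/C=C(\C)CCCC(C)=O)cc1 | intermediate
20 | 2-methyl-2-[(4E,6S,8E)-6-(tert-butyldimethylsilyloxy)-11-(4-methoxybenzyloxy)-4,8-dimethylundeca-4,8-dien-1-yl]oxirane (both C4 epimers) | COc1ccc(COCC/C=C(\C)C[C@H](O[Si](C)(C)C(C)(C)C)/C=C(\C)CCCC2(C)CO2)cc1 | intermediate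
21 | tertiary C4 radical with C18–O–Ti(Cl)Cp2 arm, open chain (formed in situ) | COc1ccc(COCC/C=C(\C)C[C@H](O[Si](C)(C)C(C)(C)C)/C=C(\C)CCC[C](C)CO[Ti+2]Cl)cc1.[cH-]1cccc1.[cH-]1cccc1 | intermediate
22 | monocyclic tertiary C10 radical, ring A closed (formed in situ) | COc1ccc(COCC/C=C(\C)C[C@H](O[Si](C)(C)C(C)(C)C)[C@@H]2[C](C)CCC[C@@]2(C)CO[Ti+2]Cl)cc1.[cH-]1cccc1.[cH-]1cccc1 | intermediate
23 | bicyclic tertiary C8 radical, rings A and B closed (formed in situ) | C[C]1C[C@H](O[Si](C)(C)C(C)(C)C)[C@@H]2[C@](C)(CCC[C@@]2(C)CO[Ti+2]Cl)[C@H]1CCOCc1ccc(OC)cc1.[cH-]1cccc1.[cH-]1cccc1 | intermediate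
24 | chlorotitanocene 18-alkoxide of 25 (formed in situ) | C=C1C[C@H](O[Si](C)(C)C(C)(C)C)[C@@H]2[C@](C)(CCC[C@@]2(C)CO[Ti+2]Cl)[C@H]1CCOCc1ccc(OC)cc1.[cH-]1cccc1.[cH-]1cccc1 | intermediate
25 | (4R,5R,6S,9S,10R)-6α-(tert-butyldimethylsilyloxy)-12-(4-methoxybenzyloxy)-13,14,15,16-tetranorlabd-8(17)-en-18-ol; trans-decalin, 4α-CH2OH, 4β-CH3, 10β-CH3, 9β-CH2CH2OPMB | C=C1C[C@H](O[Si](C)(C)C(C)(C)C)[C@@H]2[C@](C)(CCC[C@@]2(C)CO)[C@H]1CCOCc1ccc(OC)cc1 | intermediate
26 | 18-O-triethylsilyl ether of 25 | C=C1C[C@H](O[Si](C)(C)C(C)(C)C)[C@@H]2[C@](C)(CCC[C@@]2(C)CO[Si](CC)(CC)CC)[C@H]1CCOCc1ccc(OC)cc1 | intermediate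
27 | 6α-(tert-butyldimethylsilyloxy)-18-(triethylsilyloxy)-13,14,15,16-tetranorlabd-8(17)-en-12-ol | C=C1C[C@H](O[Si](C)(C)C(C)(C)C)[C@@H]2[C@](C)(CCC[C@@]2(C)CO[Si](CC)(CC)CC)[C@H]1CCO | intermediate
28 | 12-iodo-6α-(tert-butyldimethylsilyloxy)-18-(triethylsilyloxy)-13,14,15,16-tetranorlabd-8(17)-ene | C=C1C[C@H](O[Si](C)(C)C(C)(C)C)[C@@H]2[C@](C)(CCC[C@@]2(C)CO[Si](CC)(CC)CC)[C@H]1CCI | intermediate
29 | lithium acetylide–ethylenediamine complex | [Li]C#C.NCCN | starting material
30 | 6α-(tert-butyldimethylsilyloxy)-18-(triethylsilyloxy)-15,16-dinorlabd-8(17)-en-13-yne | C=C1C[C@H](O[Si](C)(C)C(C)(C)C)[C@@H]2[C@](C)(CCC[C@@]2(C)CO[Si](CC)(CC)CC)[C@H]1CCC#C | intermediate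
31 | (E)-alkenyldimethylalane from 30, Al on C14, methyl on C13 (formed in situ) | C=C1C[C@H](O[Si](C)(C)C(C)(C)C)[C@@H]2[C@](C)(CCC[C@@]2(C)CO[Si](CC)(CC)CC)[C@H]1CC/C(C)=C/[Al](C)C | intermediate
32 | lithium butyl(alkenyl)dimethylalanate from 31 (formed in situ) | [Li+].C=C1C[C@H](O[Si](C)(C)C(C)(C)C)[C@@H]2[C@](C)(CCC[C@@]2(C)CO[Si](CC)(CC)CC)[C@H]1CC/C(C)=C/[Al-](C)(C)CCCC | intermediate
33 | (13E)-6α-(tert-butyldimethylsilyloxy)-18-(triethylsilyloxy)labda-8(17),13-dien-15-ol | C=C1C[C@H](O[Si](C)(C)C(C)(C)C)[C@@H]2[C@](C)(CCC[C@@]2(C)CO[Si](CC)(CC)CC)[C@H]1CC/C(C)=C/CO | intermediate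
34 | (13E)-6α-(tert-butyldimethylsilyloxy)-18-(triethylsilyloxy)labda-8(17),13-dien-15-al | C=C1C[C@H](O[Si](C)(C)C(C)(C)C)[C@@H]2[C@](C)(CCC[C@@]2(C)CO[Si](CC)(CC)CC)[C@H]1CC/C(C)=C/C=O | intermediate
35 | 4-methylfuran-2(5H)-one | CC1=CC(=O)OC1 | starting material
36 | 4-methyl-2-(trimethylsilyloxy)furan | Cc1coc(O[Si](C)(C)C)c1 | intermediate
37 | (13E,15S)-6α-(tert-butyldimethylsilyloxy)-15-hydroxy-15-[(2S)-3-methyl-5-oxo-2,5-dihydrofuran-2-yl]-18-(triethylsilyloxy)labda-8(17),13-diene | C=C1C[C@H](O[Si](C)(C)C(C)(C)C)[C@@H]2[C@](C)(CCC[C@@]2(C)CO[Si](CC)(CC)CC)[C@H]1CC/C(C)=C/[C@H](O)[C@H]1OC(=O)C=C1C | intermediate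
38 | 15-O-tert-butyldimethylsilyl ether of 37 | C=C1C[C@H](O[Si](C)(C)C(C)(C)C)[C@@H]2[C@](C)(CCC[C@@]2(C)CO[Si](CC)(CC)CC)[C@H]1CC/C(C)=C/[C@H](O[Si](C)(C)C(C)(C)C)[C@H]1OC(=O)C=C1C | intermediate
39 | (13E,15S)-6α,15-bis(tert-butyldimethylsilyloxy)-15-[(2S)-3-methyl-5-oxo-2,5-dihydrofuran-2-yl]labda-8(17),13-dien-18-ol | C=C1C[C@H](O[Si](C)(C)C(C)(C)C)[C@@H]2[C@](C)(CCC[C@@]2(C)CO)[C@H]1CC/C(C)=C/[C@H](O[Si](C)(C)C(C)(C)C)[C@H]1OC(=O)C=C1C | intermediate
40 | (13E,15S)-6α,15-bis(tert-butyldimethylsilyloxy)-15-[(2S)-3-methyl-5-oxo-2,5-dihydrofuran-2-yl]labda-8(17),13-dien-18-al | C=C1C[C@H](O[Si](C)(C)C(C)(C)C)[C@@H]2[C@](C)(CCC[C@@]2(C)C=O)[C@H]1CC/C(C)=C/[C@H](O[Si](C)(C)C(C)(C)C)[C@H]1OC(=O)C=C1C | intermediate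
41 | CNP0113661.1, (4R,5R,6S,9S,10R,13E,15S)-6α,15-dihydroxy-15-[(2S)-3-methyl-5-oxo-2,5-dihydrofuran-2-yl]labda-8(17),13-dien-18-al | C=C1C[C@H](O)[C@@H]2[C@](C)(CCC[C@@]2(C)C=O)[C@H]1CC/C(C)=C/[C@H](O)[C@H]1OC(=O)C=C1C | target

**Step count**

Total step count: 26.
Longest linear sequence: 25 steps (steps 1–20 and 22–26, from but-3-yn-1-ol); step 21 is the only side branch.

**Steps most likely to fail**

1. Step 14 (bears the label "Proposed new method:"). What may go wrong: the tertiary radical 21 may be captured and eliminated before it adds to the hindered C5, the cascade may stop after ring A, or the radical may attack the wrong face of C5. The fallback uses known chemistry, sets out from 18 and comes back at 26. The terminal alkene of 18 is moved by one position with [CpRu(MeCN)(κ2-P,N-L)]PF6 (L = 2-(diisopropylphosphino)-4-tert-butyl-1-methylimidazole) to give the (E)-propenyl isomer F1. Cross-metathesis with methacrolein (second-generation Hoveyda–Grubbs catalyst) should give the (E)-2-methyl enal F2 with loss of propene, and NaBH4/CeCl3 the allylic alcohol F3. Sharpless asymmetric epoxidation (Ti(OiPr)4, L-(+)-diethyl tartrate, t-BuOOH) should give the (3S,4S)-epoxy alcohol F4, which TESCl converts into the silyl ether F5. The precedented Cp2TiCl cyclization of this trisubstituted 3,4-epoxide should give the 3β-hydroxy decalin F6; here the C3 stereocentre (titanoxy group equatorial in the chair) fixes the face at C5 and reinforces C6. The phenyl thionocarbonate F7 (PhOC(S)Cl, DMAP, pyridine) is then reduced with Bu3SnH/AIBN (Barton–McCombie deoxygenation) to 26.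

2. Step 22. What may go wrong: a low threo/erythro ratio or poor facial control at the two new centres, or sluggish addition to the β,β-disubstituted enal. The fallback sets out from 34 and comes back at 38. Evans syn-aldol reaction of 34 with the boron enolate (Bu2BOTf, Et3N) of the glycolyl imide F8 should give the syn adduct F9, both new centres being set by the auxiliary. AlMe3/MeONHMe·HCl converts it into the Weinreb amide F10 and releases the auxiliary; TBSOTf/2,6-lutidine gives the silyl ether F11; MeMgBr gives the methyl ketone F12; DDQ removes the PMB group to give the α-hydroxy ketone F13. Ph3P=C=C=O in warm toluene acylates the hydroxyl, and the resulting ylide closes the butenolide by intramolecular Wittig reaction to give 38.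

3. Step 8. What may go wrong: the C8=C9 double bond may migrate into conjugation with the ynone (the methylene between alkene and ynone is acidic), or enantioselection may be incomplete. The fallback sets out from 9 (with alkyne 10) and comes back at 14. Catalytic enantioselective alkynylation of aldehyde 9 with 10 (Me2Zn, the ProPhenol enantiomer that gives the S carbinol, Ph3PO, toluene, 0 °C) should form 14 directly, so that ynone 13 is never made and no new compound arises (F0).

**Further compounds**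

F1 | step 14 | (3E,6S,7E,11E)-6-(tert-butyldimethylsilyloxy)-1-(4-methoxybenzyloxy)-4,8-dimethyltrideca-3,7,11-triene | COc1ccc(COCC/C=C(\C)C[C@H](O[Si](C)(C)C(C)(C)C)/C=C(\C)CC/C=C/C)cc1
F2 | step 14 | (2E,6E,8S,10E)-8-(tert-butyldimethylsilyloxy)-13-(4-methoxybenzyloxy)-2,6,10-trimethyltrideca-2,6,10-trienal | COc1ccc(COCC/C=C(\C)C[C@H](O[Si](C)(C)C(C)(C)C)/C=C(\C)CC/C=C(\C)C=O)cc1
F3 | step 14 | (2E,6E,8S,10E)-8-(tert-butyldimethylsilyloxy)-13-(4-methoxybenzyloxy)-2,6,10-trimethyltrideca-2,6,10-trien-1-ol | COc1ccc(COCC/C=C(\C)C[C@H](O[Si](C)(C)C(C)(C)C)/C=C(\C)CC/C=C(\C)CO)cc1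
F4 | step 14 | {(2S,3S)-3-[(3E,5S,7E)-5-(tert-butyldimethylsilyloxy)-10-(4-methoxybenzyloxy)-3,7-dimethyldeca-3,7-dien-1-yl]-2-methyloxiran-2-yl}methanol | COc1ccc(COCC/C=C(\C)C[C@H](O[Si](C)(C)C(C)(C)C)/C=C(\C)CC[C@@H]2O[C@@]2(C)CO)cc1
F5 | step 14 | triethylsilyl ether of F4 | COc1ccc(COCC/C=C(\C)C[C@H](O[Si](C)(C)C(C)(C)C)/C=C(\C)CC[C@@H]2O[C@@]2(C)CO[Si](CC)(CC)CC)cc1
F6 | step 14 | 6α-(tert-butyldimethylsilyloxy)-12-(4-methoxybenzyloxy)-18-(triethylsilyloxy)-13,14,15,16-tetranorlabd-8(17)-en-3β-ol | C=C1C[C@H](O[Si](C)(C)C(C)(C)C)[C@@H]2[C@](C)(CC[C@H](O)[C@@]2(C)CO[Si](CC)(CC)CC)[C@H]1CCOCc1ccc(OC)cc1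
F7 | step 14 | 3-O-(phenoxythiocarbonyl) derivative of F6 | C=C1C[C@H](O[Si](C)(C)C(C)(C)C)[C@@H]2[C@](C)(CC[C@H](OC(=S)Oc3ccccc3)[C@@]2(C)CO[Si](CC)(CC)CC)[C@H]1CCOCc1ccc(OC)cc1
F8 | step 22 | (R)-4-benzyl-3-[(4-methoxybenzyloxy)acetyl]oxazolidin-2-one | COc1ccc(COCC(=O)N2[C@H](Cc3ccccc3)COC2=O)cc1
F9 | step 22 | Evans syn aldol adduct of 34 and F8: acyl C2 (R, OPMB), C3 = C15 (S, OH) | C=C1C[C@H](O[Si](C)(C)C(C)(C)C)[C@@H]2[C@](C)(CCC[C@@]2(C)CO[Si](CC)(CC)CC)[C@H]1CC/C(C)=C/[C@H](O)[C@@H](OCc1ccc(OC)cc1)C(=O)N1[C@H](Cc2ccccc2)COC1=O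
F10 | step 22 | N-methoxy-N-methylamide from F9 | C=C1C[C@H](O[Si](C)(C)C(C)(C)C)[C@@H]2[C@](C)(CCC[C@@]2(C)CO[Si](CC)(CC)CC)[C@H]1CC/C(C)=C/[C@H](O)[C@@H](OCc1ccc(OC)cc1)C(=O)N(C)OC
F11 | step 22 | 15-O-tert-butyldimethylsilyl ether of F10 | C=C1C[C@H](O[Si](C)(C)C(C)(C)C)[C@@H]2[C@](C)(CCC[C@@]2(C)CO[Si](CC)(CC)CC)[C@H]1CC/C(C)=C/[C@H](O[Si](C)(C)C(C)(C)C)[C@@H](OCc1ccc(OC)cc1)C(=O)N(C)OC
F12 | step 22 | methyl ketone from F11 | C=C1C[C@H](O[Si](C)(C)C(C)(C)C)[C@@H]2[C@](C)(CCC[C@@]2(C)CO[Si](CC)(CC)CC)[C@H]1CC/C(C)=C/[C@H](O[Si](C)(C)C(C)(C)C)[C@@H](OCc1ccc(OC)cc1)C(C)=O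
F13 | step 22 | α-hydroxy methyl ketone from F12 | C=C1C[C@H](O[Si](C)(C)C(C)(C)C)[C@@H]2[C@](C)(CCC[C@@]2(C)CO[Si](CC)(CC)CC)[C@H]1CC/C(C)=C/[C@H](O[Si](C)(C)C(C)(C)C)[C@@H](O)C(C)=O
F0 | step 8 | none | none
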